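A direct plan would set the carbinol carbon and the neighbouring ring carbon by an auxiliary-controlled syn aldol that gives imide A1, would degrade it to the β-substituted γ-butyrolactone A2, would benzylate the enolate of lactone A2 trans to the side chain, and would reduce the product to the 1,4-diol A3, which would be closed to the tetrahydrofuran at oxygen before the phenols are freed. Its weakest steps would be three. The oxidation-state shuttle between imide A1 and diol A3 (auxiliary reduction, alkene cleavage, lactol oxidation, lactone reduction, carbinol silylation and desilylation) would add about half of the steps without adding a skeletal bond. The enolate benzylation of lactone A2 would have to deliver one face next to a bulky silyloxybenzyl group with a labile, electron-rich benzylic bromide. The final hydrogenolysis of the aryl benzyl ethers would compete with C–O hydrogenolysis of the electron-rich benzylic alcohol.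

The tetrahydrofuran (ring atoms O1, C2, C3, C4, C5; carbinol carbon on C3, benzyl on C4) would not be closed at oxygen but contracted out of a seven-membered ring. C3, which carries an exocyclic oxygenated carbon next to the ring CH2–O at C2, is the retron of a 1,3-O→C shift of a cyclic vinyl acetal. An enantioselective Heck benzylation of 4,7-dihydro-1,3-dioxepine would set C4 and give that vinyl acetal; a Lewis acid would then turn one acetal C–O bond into the C2–C3 bond, placing C3 trans to C4. No lactone, diol cyclisation, carbinol protection or benzyl ether would be needed; the carbinol would be set last by ketone reduction.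

Key step: step 5

Assumption (chemistry): the sense of induction of the phosphoramidite ligand in step 4 cannot be predicted with confidence; the ligand antipode that gives (R)-6 would be chosen after a first run, and the R series is drawn throughout.

Step 1
Reactants: 1 syringaldehyde (4-hydroxy-3,5-dimethoxybenzaldehyde)
Product: 2 3,5-dimethoxy-4-[(triisopropylsilyl)oxy]benzaldehyde
Conditions: TIPSCl, imidazole, DMAP (cat.), DMF, 40 °C
Reagents that add atoms: chlorotriisopropylsilane, CC(C)[Si](Cl)(C(C)C)C(C)C
Why: Imidazole-promoted silyl ether formation at the only acidic hydroxyl gives an aryl triisopropylsilyl ether that should survive the later palladium, Lewis-acid, aryllithium, periodinane and borane steps and leave with fluoride, so that neither acid nor hydrogenolysis is needed at the end.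

Step 2
Reactants: 2 3,5-dimethoxy-4-[(triisopropylsilyl)oxy]benzaldehyde
Product: 3 {3,5-dimethoxy-4-[(triisopropylsilyl)oxy]phenyl}methanol
Conditions: NaBH4, MeOH/THF, 0 °C
Reagents that add atoms: none
Why: Borohydride reduction of the aryl aldehyde to the benzylic alcohol is chemoselective because nothing else in the molecule is reducible.

Step 3
Reactants: 3 {3,5-dimethoxy-4-[(triisopropylsilyl)oxy]phenyl}methanol
Product: 4 3,5-dimethoxy-4-[(triisopropylsilyl)oxy]benzyl trifluoroacetate
Conditions: (CF3CO)2O, pyridine, CH2Cl2, 0 °C; used crude without chromatography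
Reagents that add atoms: trifluoroacetic anhydride, O=C(OC(=O)C(F)(F)F)C(F)(F)F
Why: O-Acylation with the anhydride installs the benzylic trifluoroacetate that zerovalent palladium cleaves in the next step, and the ester is used at once because this electron-rich benzylic ester ionises easily.

Step 4
Reactants: 4 3,5-dimethoxy-4-[(triisopropylsilyl)oxy]benzyl trifluoroacetate; 5 4,7-dihydro-1,3-dioxepine (4 equiv)
Product: 6 (R)-5-{3,5-dimethoxy-4-[(triisopropylsilyl)oxy]benzyl}-4,5-dihydro-1,3-dioxepine
Conditions: Pd(dba)2 (5 mol%), BINOL-derived phosphoramidite (MonoPhos type, 12 mol%), Li2CO3, THF, 60 °C; chromatography on Et3N-washed silica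
Reagents that add atoms: none
Why: In this enantioselective Mizoroki–Heck benzylation of a cyclic olefin, zerovalent palladium inserts into the benzylic C–O bond, the benzylpalladium species adds syn across the cis alkene of the mirror-symmetric dioxepine, and syn β-hydride elimination can only use a C7 hydrogen (the C5 hydrogen is anti to palladium), which moves the double bond next to O1 and gives the vinyl acetal, while the chiral ligand chooses between the two enantiotopic alkene carbons and so sets C5 (the later ring C4) as R.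

Step 5
Reactants: 6 (R)-5-{3,5-dimethoxy-4-[(triisopropylsilyl)oxy]benzyl}-4,5-dihydro-1,3-dioxepine
Product: 8 (3R,4R)-4-{3,5-dimethoxy-4-[(triisopropylsilyl)oxy]benzyl}tetrahydrofuran-3-carbaldehyde, via enolate–oxocarbenium zwitterion 7 (not isolated)
Conditions: BF3·OEt2 (20 mol%), CH2Cl2, −78 → −30 °C; Et3N quench
Reagents that add atoms: none
Why: BF3 binds the vinylic acetal oxygen O1 and the C2–O1 bond ionises, because the enolate is the better leaving group and the alkyl oxygen O3 keeps a stabilised oxocarbenium ion, giving the tethered Z-enolate/oxocarbenium pair 7, whose enolate α-carbon (dioxepine C6) then attacks the formaldehyde-derived carbon C2. The closest known reaction type is the Lewis-acid 1,3-O→C rearrangement of 4,5-dihydro-1,3-dioxepines (cyclic vinyl acetals) to tetrahydrofuran-3-carbaldehydes, a Petasis–Ferrier-type ring contraction. The tetrahydrofuran closes by a 5-(enolexo)-endo-trig Mukaiyama-type aldol addition that forms the C2–C3 bond of the product, and the seven-membered ring contracts without loss of atoms, O1 becoming the aldehyde oxygen. The benzyl-bearing centre is untouched because no bond to it is broken; the new C3 centre is set trans by allylic 1,3-strain in the Z-enolate, which places the C5 hydrogen in the enolate plane so that the oxocarbenium arm and the benzyl group occupy opposite faces, and because C3 is α to the aldehyde the trans isomer is also the thermodynamic one. The step needs ionisation at O1 and not at O3, and no arene trapping: ionisation at O3 would give an unproductive vinyloxy-substituted cation that can only re-close, and Friedel–Crafts attack by the silyloxy-dimethoxyphenyl ring would need a seven-membered transition state, whereas the enolate attack is five-membered.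

Step 6
Reactants: 9 4-bromo-2,6-dimethoxyphenol
Product: 10 (4-bromo-2,6-dimethoxyphenoxy)triisopropylsilane
Conditions: TIPSCl, imidazole, DMAP (cat.), DMF, 40 °C
Reagents that add atoms: chlorotriisopropylsilane, CC(C)[Si](Cl)(C(C)C)C(C)C
Why: The same imidazole-promoted silylation masks the phenol so that the aryl bromide can be lithiated, and a silyl group para to the lithium cannot migrate to carbon.

Step 7
Reactants: 10 (4-bromo-2,6-dimethoxyphenoxy)triisopropylsilane; 8 (3R,4R)-4-{3,5-dimethoxy-4-[(triisopropylsilyl)oxy]benzyl}tetrahydrofuran-3-carbaldehyde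
Product: 12 {(3R,4R)-4-{3,5-dimethoxy-4-[(triisopropylsilyl)oxy]benzyl}tetrahydrofuran-3-yl}{3,5-dimethoxy-4-[(triisopropylsilyl)oxy]phenyl}methanol (both carbinol epimers), via aryllithium 11 (not isolated)
Conditions: 10, n-BuLi, THF, −78 °C; then 8, −78 °C; NH4Cl (aq)
Reagents that add atoms: none
Why: Bromine–lithium exchange followed by 1,2-addition of the aryllithium to the aldehyde forms the aryl–carbinol bond, and the new carbinol centre needs no control (Felkin–Anh addition should favour the unwanted R epimer) because both epimers converge on the ketone in the next step.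

Step 8
Reactants: 12 {(3R,4R)-4-{3,5-dimethoxy-4-[(triisopropylsilyl)oxy]benzyl}tetrahydrofuran-3-yl}{3,5-dimethoxy-4-[(triisopropylsilyl)oxy]phenyl}methanol (both carbinol epimers)
Product: 13 {(3R,4R)-4-{3,5-dimethoxy-4-[(triisopropylsilyl)oxy]benzyl}tetrahydrofuran-3-yl}{3,5-dimethoxy-4-[(triisopropylsilyl)oxy]phenyl}methanone
Conditions: Dess–Martin periodinane, CH2Cl2, 0 °C → rt
Reagents that add atoms: none
Why: Dess–Martin oxidation of the benzylic alcohol to the aryl ketone is neutral and fast, so the α-centre, which is trans and thermodynamically preferred in any case, is not at risk.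

Step 9
Reactants: 13 {(3R,4R)-4-{3,5-dimethoxy-4-[(triisopropylsilyl)oxy]benzyl}tetrahydrofuran-3-yl}{3,5-dimethoxy-4-[(triisopropylsilyl)oxy]phenyl}methanone
Product: 14 (S)-{(3R,4R)-4-{3,5-dimethoxy-4-[(triisopropylsilyl)oxy]benzyl}tetrahydrofuran-3-yl}{3,5-dimethoxy-4-[(triisopropylsilyl)oxy]phenyl}methanol
Conditions: 2-methyl-CBS-oxazaborolidine (20 mol%, enantiomer chosen for the carbinol configuration of 14), BH3·SMe2, THF, −30 °C; MeOH quench
Reagents that add atoms: none
Why: In this Corey–Bakshi–Shibata reduction the chosen oxazaborolidine–borane complex binds the ketone oxygen at the lone pair anti to the aryl group (the larger substituent) and delivers hydride to the face that gives the S carbinol, which is also the face favoured by Felkin–Anh attack anti to the C4 branch of the ring, so reagent and substrate control should be matched.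

Step 10
Reactants: 14 (S)-{(3R,4R)-4-{3,5-dimethoxy-4-[(triisopropylsilyl)oxy]benzyl}tetrahydrofuran-3-yl}{3,5-dimethoxy-4-[(triisopropylsilyl)oxy]phenyl}methanol
Product: 15 (S)-(4-hydroxy-3,5-dimethoxyphenyl)[(3R,4R)-4-(4-hydroxy-3,5-dimethoxybenzyl)tetrahydrofuran-3-yl]methanol (target)
Conditions: n-Bu4NF, THF, 0 °C; NH4Cl (aq)
Reagents that add atoms: none
Why: Fluoride desilylation, driven by the Si–F bond, cleaves both aryl silyl ethers without acid, which would ionise the electron-rich benzylic alcohol, and without hydrogen, so all three stereocentres are untouched.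

**Compound list**
1 | syringaldehyde (4-hydroxy-3,5-dimethoxybenzaldehyde) | COc1cc(C=O)cc(OC)c1O | starting material
2 | 3,5-dimethoxy-4-[(triisopropylsilyl)oxy]benzaldehyde | COc1cc(C=O)cc(OC)c1O[Si](C(C)C)(C(C)C)C(C)C | intermediate
3 | {3,5-dimethoxy-4-[(triisopropylsilyl)oxy]phenyl}methanol | COc1cc(CO)cc(OC)c1O[Si](C(C)C)(C(C)C)C(C)C | intermediate
4 | 3,5-dimethoxy-4-[(triisopropylsilyl)oxy]benzyl trifluoroacetate | COc1cc(COC(=O)C(F)(F)F)cc(OC)c1O[Si](C(C)C)(C(C)C)C(C)C | intermediate
5 | 4,7-dihydro-1,3-dioxepine (formaldehyde acetal of cis-but-2-ene-1,4-diol) | C1OCC=CCO1 | starting material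
6 | (R)-5-{3,5-dimethoxy-4-[(triisopropylsilyl)oxy]benzyl}-4,5-dihydro-1,3-dioxepine | COc1cc(C[C@H]2COCOC=C2)cc(OC)c1O[Si](C(C)C)(C(C)C)C(C)C | intermediate
7 | ring-opened form of 6: BF3-bound (Z)-enolate tethered through CH2–O to a methyleneoxonium ion (R at the benzyl-bearing carbon) | COc1cc(C[C@@H](C[O+]=C)/C=C\O[B-](F)(F)F)cc(OC)c1O[Si](C(C)C)(C(C)C)C(C)C | intermediate
8 | (3R,4R)-4-{3,5-dimethoxy-4-[(triisopropylsilyl)oxy]benzyl}tetrahydrofuran-3-carbaldehyde | COc1cc(C[C@H]2COC[C@@H]2C=O)cc(OC)c1O[Si](C(C)C)(C(C)C)C(C)C | intermediate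
9 | 4-bromo-2,6-dimethoxyphenol | COc1cc(Br)cc(OC)c1O | starting material
10 | (4-bromo-2,6-dimethoxyphenoxy)triisopropylsilane | COc1cc(Br)cc(OC)c1O[Si](C(C)C)(C(C)C)C(C)C | intermediate
11 | {3,5-dimethoxy-4-[(triisopropylsilyl)oxy]phenyl}lithium | [Li]c1cc(OC)c(O[Si](C(C)C)(C(C)C)C(C)C)c(OC)c1 | intermediate
12 | {(3R,4R)-4-{3,5-dimethoxy-4-[(triisopropylsilyl)oxy]benzyl}tetrahydrofuran-3-yl}{3,5-dimethoxy-4-[(triisopropylsilyl)oxy]phenyl}methanol (both carbinol epimers) | COc1cc(C[C@H]2COC[C@@H]2C(O)c2cc(OC)c(O[Si](C(C)C)(C(C)C)C(C)C)c(OC)c2)cc(OC)c1O[Si](C(C)C)(C(C)C)C(C)C | intermediate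
13 | {(3R,4R)-4-{3,5-dimethoxy-4-[(triisopropylsilyl)oxy]benzyl}tetrahydrofuran-3-yl}{3,5-dimethoxy-4-[(triisopropylsilyl)oxy]phenyl}methanone | COc1cc(C[C@H]2COC[C@@H]2C(=O)c2cc(OC)c(O[Si](C(C)C)(C(C)C)C(C)C)c(OC)c2)cc(OC)c1O[Si](C(C)C)(C(C)C)C(C)C | intermediate
14 | (S)-{(3R,4R)-4-{3,5-dimethoxy-4-[(triisopropylsilyl)oxy]benzyl}tetrahydrofuran-3-yl}{3,5-dimethoxy-4-[(triisopropylsilyl)oxy]phenyl}methanol | COc1cc(C[C@H]2COC[C@@H]2[C@H](O)c2cc(OC)c(O[Si](C(C)C)(C(C)C)C(C)C)c(OC)c2)cc(OC)c1O[Si](C(C)C)(C(C)C)C(C)C | intermediate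
15 | (S)-(4-hydroxy-3,5-dimethoxyphenyl)[(3R,4R)-4-(4-hydroxy-3,5-dimethoxybenzyl)tetrahydrofuran-3-yl]methanol | COc1cc(C[C@H]2COC[C@@H]2[C@H](O)c2cc(OC)c(O)c(OC)c2)cc(OC)c1O | target

**Step count and risks**

Total step count: 10. Longest linear sequence: 9 (steps 1–5 and 7–10; step 6 is a one-step side branch).

Steps most likely to fail:

Step 4 (Heck benzylation). The electron-rich benzylic trifluoroacetate may solvolyse or homocouple before it inserts, the ligand may discriminate the two enantiotopic alkene carbons only moderately, or palladium hydride re-addition may move the double bond. The fallback sets out from 3 and comes back at 8; it sets the benzylic centre by auxiliary-controlled enolate alkylation and uses an open-chain version of the same C–C closure. PBr3 would give benzylic bromide F1. The sodium enolate (NaN(SiMe3)2, THF, −78 °C) of N-pentenoyl oxazolidinone F2, made from (R)-4-benzyloxazolidin-2-one and pent-4-enoyl chloride, would be alkylated by F1 to alkylated imide F3 (Evans alkylation, electrophile anti to the auxiliary benzyl group). LiBH4 would give primary alcohol F4, MOMCl/i-Pr2NEt would give methoxymethyl ether F5, and OsO4/NaIO4 would cleave the alkene to aldehyde F6. Me3SiOTf/Et3N would give silyl enol ether F7, and BF3·OEt2 would ionise the methoxymethyl acetal so that the same five-membered enol/oxocarbenium closure as in step 5 would give 8.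

Step 5 (ring contraction). The Lewis acid may ionise the acetal at the alkyl oxygen instead of the vinylic one, traces of water may hydrolyse the enol ether so that formaldehyde is lost, or recombination with the unsubstituted oxocarbenium ion may be slow and give oligomers. The fallback sets out from 6 and comes back at 8; the one-carbon unit is brought in by formylation of an enol ether, and the ring oxygen stays where it was. Aqueous acetic acid in THF would hydrolyse the vinyl acetal to lactol F8 with loss of formaldehyde. MsCl/Et3N would dehydrate it to 2,3-dihydrofuran F9. Vilsmeier–Haack formylation (POCl3, DMF, then aqueous NaOAc) at the enol ether β-carbon would give formyl dihydrofuran F10. Hydrogenation of the enal double bond (H2, Pd/C, EtOAc) would add hydrogen anti to the benzyl group and give mainly cis aldehyde F11, and equilibration with a trace of DBU would give the trans aldehyde 8.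

Step 9 (ketone reduction). Hydride delivery may be poorly face-selective, because the two ring branches at C3 differ little and the ring oxygen can bind borane. The fallback sets out from 12 and comes back at 14; it inverts the carbinol instead of reducing the ketone. The (R)-carbinol F12, the epimer of 12 that the addition in step 7 should favour, would be separated by chromatography and converted by Mitsunobu esterification (4-nitrobenzoic acid, PPh3, DIAD) with inversion to 4-nitrobenzoate F13. K2CO3 in MeOH at 0 °C, with short exposure, would cleave the ester to 14.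

**Further compounds**
F1 | step 4 | [4-(bromomethyl)-2,6-dimethoxyphenoxy]triisopropylsilane | COc1cc(CBr)cc(OC)c1O[Si](C(C)C)(C(C)C)C(C)C
F2 | step 4 | (R)-4-benzyl-3-(pent-4-enoyl)oxazolidin-2-one | C=CCCC(=O)N1[C@H](Cc2ccccc2)COC1=O
F3 | step 4 | (R)-4-benzyl-3-[(S)-2-{3,5-dimethoxy-4-[(triisopropylsilyl)oxy]benzyl}pent-4-enoyl]oxazolidin-2-one | COc1cc(C[C@H](CC=C)C(=O)N2[C@H](Cc3ccccc3)COC2=O)cc(OC)c1O[Si](C(C)C)(C(C)C)C(C)C
F4 | step 4 | (S)-2-{3,5-dimethoxy-4-[(triisopropylsilyl)oxy]benzyl}pent-4-en-1-ol | COc1cc(C[C@H](CC=C)CO)cc(OC)c1O[Si](C(C)C)(C(C)C)C(C)C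
F5 | step 4 | {4-[(2S)-2-[(methoxymethoxy)methyl]pent-4-en-1-yl]-2,6-dimethoxyphenoxy}triisopropylsilane | COc1cc(C[C@H](CC=C)COCOC)cc(OC)c1O[Si](C(C)C)(C(C)C)C(C)C
F6 | step 4 | (R)-3-{3,5-dimethoxy-4-[(triisopropylsilyl)oxy]benzyl}-4-(methoxymethoxy)butanal | COc1cc(C[C@H](CC=O)COCOC)cc(OC)c1O[Si](C(C)C)(C(C)C)C(C)C
F7 | step 4 | {[(3R)-3-{3,5-dimethoxy-4-[(triisopropylsilyl)oxy]benzyl}-4-(methoxymethoxy)but-1-en-1-yl]oxy}trimethylsilane (E/Z mixture) | COc1cc(C[C@H](C=CO[Si](C)(C)C)COCOC)cc(OC)c1O[Si](C(C)C)(C(C)C)C(C)C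
F8 | step 5 | (4R)-4-{3,5-dimethoxy-4-[(triisopropylsilyl)oxy]benzyl}tetrahydrofuran-2-ol (both anomers) | COc1cc(C[C@H]2COC(O)C2)cc(OC)c1O[Si](C(C)C)(C(C)C)C(C)C
F9 | step 5 | (R)-3-{3,5-dimethoxy-4-[(triisopropylsilyl)oxy]benzyl}-2,3-dihydrofuran | COc1cc(C[C@H]2COC=C2)cc(OC)c1O[Si](C(C)C)(C(C)C)C(C)C
F10 | step 5 | (R)-4-{3,5-dimethoxy-4-[(triisopropylsilyl)oxy]benzyl}-4,5-dihydrofuran-3-carbaldehyde | COc1cc(C[C@H]2COC=C2C=O)cc(OC)c1O[Si](C(C)C)(C(C)C)C(C)C
F11 | step 5 | (3S,4R)-4-{3,5-dimethoxy-4-[(triisopropylsilyl)oxy]benzyl}tetrahydrofuran-3-carbaldehyde (cis) | COc1cc(C[C@H]2COC[C@H]2C=O)cc(OC)c1O[Si](C(C)C)(C(C)C)C(C)C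
F12 | step 9 | (R)-{(3R,4R)-4-{3,5-dimethoxy-4-[(triisopropylsilyl)oxy]benzyl}tetrahydrofuran-3-yl}{3,5-dimethoxy-4-[(triisopropylsilyl)oxy]phenyl}methanol | COc1cc(C[C@H]2COC[C@@H]2[C@@H](O)c2cc(OC)c(O[Si](C(C)C)(C(C)C)C(C)C)c(OC)c2)cc(OC)c1O[Si](C(C)C)(C(C)C)C(C)C
F13 | step 9 | (S)-{(3R,4R)-4-{3,5-dimethoxy-4-[(triisopropylsilyl)oxy]benzyl}tetrahydrofuran-3-yl}{3,5-dimethoxy-4-[(triisopropylsilyl)oxy]phenyl}methyl 4-nitrobenzoate | COc1cc(C[C@H]2COC[C@@H]2[C@H](OC(=O)c2ccc(cc2)[N+](=O)[O-])c2cc(OC)c(O[Si](C(C)C)(C(C)C)C(C)C)c(OC)c2)cc(OC)c1O[Si](C(C)C)(C(C)C)C(C)C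
A1 | direct plan | (S)-4-benzyl-3-[(S)-2-[(S)-[4-(benzyloxy)-3,5-dimethoxyphenyl](hydroxy)methyl]pent-4-enoyl]oxazolidin-2-one | C=CC[C@H](C(=O)N1[C@@H](Cc2ccccc2)COC1=O)[C@H](O)c1cc(OC)c(OCc2ccccc2)c(OC)c1
A2 | direct plan | (R)-4-[(S)-[4-(benzyloxy)-3,5-dimethoxyphenyl][(triisopropylsilyl)oxy]methyl]dihydrofuran-2(3H)-one | O=C1C[C@H](CO1)[C@H](O[Si](C(C)C)(C(C)C)C(C)C)c1cc(OC)c(OCc2ccccc2)c(OC)c1
A3 | direct plan | (2R,3R)-2-[4-(benzyloxy)-3,5-dimethoxybenzyl]-3-[(S)-[4-(benzyloxy)-3,5-dimethoxyphenyl][(triisopropylsilyl)oxy]methyl]butane-1,4-diol | COc1cc(C[C@@H](CO)[C@H](CO)[C@H](O[Si](C(C)C)(C(C)C)C(C)C)c2cc(OC)c(OCc3ccccc3)c(OC)c2)cc(OC)c1OCc1ccccc1
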